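(The earlier runs and the new flask are simulated for substances that don't exist; noise was put on by code.)

Thursday's run had the same charge of substrate as dawn, dusk and winter, so I opened the books there. Substrate is the limiting reagent, and each mole charged must stand in one of three entries. At 2.50 h, unbound substrate read 80.1% of the charge and product read 20.7%. The charge held on the catalyst, at one per catalyst charged, could reach 0.0296%. The two entries that were read add to 100.8%, with each reading scattered by 0.3 percentage points, and I treated the books as closed. The converted fraction can then be read twice, and the mean of the two readings is 20.3%.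

| flask | substrate | free catalyst | remark | time |
|---|---|---|---|---|
| Monday's | 0.54 M | 1.2 mM | run made earlier |  |
| Sunday's | 1.3 M | 1.2 mM | run made earlier |  |
| Saturday's | 1.8 M | 1.2 mM | run made earlier |  |
| Thursday's | 2.5 M | 0.74 mM | run made earlier |  |
| autumn | 0.60 M | 0.40 mM |  | 2.5 h |
| dawn | 2.5 M | 0.30 mM |  | 2.5 h |
| winter | 2.5 M | 1.2 mM |  | 2.5 h |
| dusk | 2.5 M | 0.40 mM |  | 2.5 h |
| noon | 1.2 M | 0.60 mM |  | 2.5 h |

| run | time / h | product / % | substrate / % |
|---|---|---|---|
| Monday's | 0.200 | 3.7 | 95.6 |
| Monday's | 0.500 | 10.3 | 89.5 |
| Monday's | 1.00 | 18.8 | 80.2 |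
| Monday's | 2.50 | 40.8 | 59.9 |
| Sunday's | 0.667 | 11.8 | 88.4 |
| Sunday's | 1.33 | 21.6 | 78.2 |
| Sunday's | 2.00 | 30.2 | 70.2 |
| Sunday's | 2.50 | 35.5 | 64.4 |
| Saturday's | 0.333 | 5.1 | 94.5 |
| Saturday's | 0.833 | 13.8 | 86.9 |
| Saturday's | 1.50 | 22.0 | 77.9 |
| Saturday's | 2.50 | 32.8 | 67.1 |
| Thursday's | 0.333 | 3.1 | 96.6 |
| Thursday's | 0.833 | 7.5 | 92.5 |
| Thursday's | 1.50 | 13.4 | 87.3 |
| Thursday's | 2.50 | 20.7 | 80.1 |

(standard deviation of a reading: 0.3 percentage points)

- reactions considered so far: substrate + free catalyst -> catalyst intermediate A; catalyst intermediate A -> catalyst intermediate B; catalyst intermediate B <-> free catalyst + product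

- the flasks put in order of amount of product, in percent of the substrate charged, best first, at 2.5 h (autumn / dawn / winter / dusk / noon)
- the amount of product, in percent of the substrate charged of the flask you put first, at 2.5 h
- the amount of product, in percent of the substrate charged of the flask you put last, at 2.5 h

I took the loss as pseudo-first-order in substrate, with its rate proportional to the catalyst charged. Dividing one flask's rate by Thursday's then removes time, provided substrate charge and duration match. The clearing number, the logarithm of the charge over what remains of it at 2.5 h, divided by the catalyst charged, is 0.307 mM⁻¹ from Thursday's run.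

So I reckoned 30.8% for winter, 11.5% for dusk and 8.79% for dawn. The same ledger gives 0.366 mM⁻¹ from Sunday's run, nearest to noon in substrate charge, and 0.432 mM⁻¹ from Monday's run, nearest to autumn in substrate charge. Those give noon 19.7% and autumn 15.9%.

The forecast gave the same order, winter > noon > autumn > dusk > dawn, with 29.3% at the top, less than my figure, and 8.8% at the bottom, and it said: “Rate is assumed proportional to catalyst”.

The flasks gave winter > noon > autumn > dusk > dawn, with winter at 30.1% and dawn at 9.06%.

    substrate + free catalyst → catalyst intermediate A (k = 202 M⁻¹ h⁻¹)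
    catalyst intermediate A → catalyst intermediate B (k = 22500 h⁻¹)
    catalyst intermediate B ⇌ free catalyst + product (K = 1.76 M, k = 948 h⁻¹)

Dawn at 9.06% still held 91% of its substrate unbound at 2.5 h. Read back from its product, dawn's clearing number is 0.317 mM⁻¹, beside the 0.307 mM⁻¹ from Thursday's run. A neighbour like dawn but charged with 0.510 mM of free catalyst comes to 14.5% by the number from Thursday's run, and that flask gave 14.7%.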